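The synthesis rests on disconnecting C4a–C5 in ring A of unit 1 (C4a, C5, C6, C7, C8, C8a). The free 5- and 7-hydroxyls flanking the C4 acyl group are the oxygenation pattern of a folded polyketide chain. In one operation the key step turns a methyl 3-oxobutanoate side chain on C8a of a cis-2,3-disubstituted dihydropyran-4-one into this phloroglucinol ring, unprotected and already distinguished from the 5''-O-benzyl-7''-O-methyl ring of unit 2. The precursor is that dihydropyranone, carrying at C3 the complete cis flavanone of unit 2. Its four stereocentres come from an asymmetric conjugate arylation (C2''), a catalyst-controlled hetero-Diels–Alder reaction (C2, C3) and a kinetic protonation (C3'').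

Key step: step 13

Remark: unprimed locants (C2–C8a) denote unit 1 and doubly primed locants unit 2 in every intermediate, whatever its systematic numbering.
Assumption: (S)-t-BuPyOx (step 3) and the (1R,2S)-aminoindanol-derived chromium catalyst (step 10) are taken to be the antipodes that lead to 2''R and to 2R,3R; if either sense proves opposite, the mirror-image ligand is used.
Remark: 1, 5, 9, 10 and 16 are purchased; 1 is the 4'-O-methyl ether of 2',4',6'-trihydroxyacetophenone, which saves a selective methylation.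

Step 1
Reactants: 1 1-(2,6-dihydroxy-4-methoxyphenyl)ethan-1-one
Product: 2 1-[2-(benzyloxy)-6-hydroxy-4-methoxyphenyl]ethan-1-one
Conditions: BnBr (1.05 equiv), K2CO3, acetone, reflux
Reagents that add atoms: benzyl bromide, BrCc1ccccc1
Why: Williamson etherification; after the first benzylation the remaining phenol is held in a hydrogen bond to the ketone and reacts far more slowly, so mono-protection should be clean.

Step 2
Reactants: 2 1-[2-(benzyloxy)-6-hydroxy-4-methoxyphenyl]ethan-1-one
Product: 4 5-(benzyloxy)-7-methoxy-4H-chromen-4-one, via enaminone 3 (not isolated)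
Conditions: Me2NCH(OMe)2, toluene, 100 °C; then conc. HCl, CH2Cl2, 40 °C
Reagents that add atoms: N,N-dimethylformamide dimethyl acetal, COC(OC)N(C)C
Why: Enaminone formation at the acetyl methyl group followed by acid-promoted addition–elimination of the phenol with loss of dimethylamine is the standard chromone annulation and installs C2''.

Step 3
Reactants: 4 5-(benzyloxy)-7-methoxy-4H-chromen-4-one; 5 (4-methoxyphenyl)boronic acid
Product: 6 (2R)-5-(benzyloxy)-7-methoxy-2-(4-methoxyphenyl)-2,3-dihydro-4H-chromen-4-one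
Conditions: Pd(OCOCF3)2 (5 mol%), (S)-t-BuPyOx (6 mol%), NH4PF6, H2O, ClCH2CH2Cl, 60 °C
Reagents that add atoms: none
Why: Asymmetric conjugate addition of an arylboronic acid to a chromone under divalent palladium–pyridine-oxazoline catalysis, in which the chiral ligand steers insertion of the C2''=C3'' bond into the aryl–palladium bond to one face and so sets C2'' (R), the flavanone being released by protonation without ring opening.

Step 4
Reactants: 6 (2R)-5-(benzyloxy)-7-methoxy-2-(4-methoxyphenyl)-2,3-dihydro-4H-chromen-4-one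
Product: 8 (2S,3S)-5-(benzyloxy)-3-bromo-7-methoxy-2-(4-methoxyphenyl)-2,3-dihydro-4H-chromen-4-one, via silyl enol ether 7 (not isolated)
Conditions: TBSOTf, Et3N, CH2Cl2, 0 °C; then NBS, THF, −78 °C
Reagents that add atoms: N-bromosuccinimide, O=C1CCC(=O)N1Br; tert-butyldimethylsilyl triflate, CC(C)(C)[Si](C)(C)OS(=O)(=O)C(F)(F)F (silyl group present in 7 only)
Why: Soft enolisation avoids the free enolate that would open the pyranone ring, and bromination of the enol silane at C3'' outruns bromination of ring A; bromine enters anti to the C2'' aryl group (trans, C2'' unchanged in space), but this centre only serves as a radical precursor.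

Step 5
Reactants: 9 tert-butyl(but-3-yn-1-yloxy)dimethylsilane; 10 N-methoxy-N-methylacetamide
Product: 11 6-[(tert-butyldimethylsilyl)oxy]hex-3-yn-2-one
Conditions: n-BuLi, THF, −78 °C; then 10, −78 → 0 °C; aq. NH4Cl
Reagents that add atoms: none
Why: Acylation of a lithium acetylide with a Weinreb amide stops at the ketone because the chelated tetrahedral adduct survives until work-up.

Step 6
Reactants: 11 6-[(tert-butyldimethylsilyl)oxy]hex-3-yn-2-one
Product: 12 (3E)-6-[(tert-butyldimethylsilyl)oxy]-4-methoxyhex-3-en-2-one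
Conditions: MeOH, DABCO (10 mol%), 0 °C → rt
Reagents that add atoms: methanol, CO
Why: Amine-catalysed oxa-Michael addition of methanol to the ynone gives the β-methoxy enone, which settles as the E isomer and places the future O1 leaving group and the C8 chain on the same carbon (C8a).

Step 7
Reactants: 12 (3E)-6-[(tert-butyldimethylsilyl)oxy]-4-methoxyhex-3-en-2-one
Product: 13 (3E)-2,6-bis[(tert-butyldimethylsilyl)oxy]-4-methoxyhexa-1,3-diene
Conditions: TBSOTf, Et3N, Et2O, 0 °C
Reagents that add atoms: tert-butyldimethylsilyl triflate, CC(C)(C)[Si](C)(C)OS(=O)(=O)C(F)(F)F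
Why: Kinetic soft enolisation of the vinylogous ester at its α'-methyl group gives the 2-silyloxy-1,3-diene, as in the preparation of Danishefsky-type dienes.

Step 8
Reactants: 8 (2S,3S)-5-(benzyloxy)-3-bromo-7-methoxy-2-(4-methoxyphenyl)-2,3-dihydro-4H-chromen-4-one; 13 (3E)-2,6-bis[(tert-butyldimethylsilyl)oxy]-4-methoxyhexa-1,3-diene
Product: 14 (2R,3S)-5-(benzyloxy)-3-{(3E)-6-[(tert-butyldimethylsilyl)oxy]-4-methoxy-2-oxohex-3-en-1-yl}-7-methoxy-2-(4-methoxyphenyl)-2,3-dihydro-4H-chromen-4-one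
Conditions: fac-Ir(ppy)3 (1 mol%), 2,6-lutidine, MeCN, blue LEDs, rt
Reagents that add atoms: none
Why: Photoredox radical alkylation of a silyl enol ether, in which the excited photocatalyst reduces the α-bromo ketone to the C3'' radical, this adds to the CH2 terminus of the electron-rich diene, and oxidation of the siloxyallyl radical with loss of the silyl group returns the β-methoxy enone; the C3–C3'' bond forms trans to the aryl group, but C3'' is flattened again in step 9.

Step 9
Reactants: 14 (2R,3S)-5-(benzyloxy)-3-{(3E)-6-[(tert-butyldimethylsilyl)oxy]-4-methoxy-2-oxohex-3-en-1-yl}-7-methoxy-2-(4-methoxyphenyl)-2,3-dihydro-4H-chromen-4-one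
Product: 15 (2S)-5-(benzyloxy)-3-{(1Z,3E)-2,6-bis[(tert-butyldimethylsilyl)oxy]-4-methoxyhexa-1,3-dien-1-yl}-4-[(tert-butyldimethylsilyl)oxy]-7-methoxy-2-(4-methoxyphenyl)-2H-chromene (C2'' unchanged in space)
Conditions: TBSOTf (3 equiv), Et3N (4 equiv), CH2Cl2, 0 °C → rt
Reagents that add atoms: tert-butyldimethylsilyl triflate, CC(C)(C)[Si](C)(C)OS(=O)(=O)C(F)(F)F
Why: Soft enolisation of both ketones gives the tetrasubstituted enol silane of the flavanone (C3'' becomes sp2, so its earlier configuration no longer matters) and the (Z)-2-silyloxy diene at the α'-carbon C3, the geometry expected for silyl triflate–amine enolisation of an alkyl ketone.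

Step 10
Reactants: 15 (2S)-5-(benzyloxy)-3-{(1Z,3E)-2,6-bis[(tert-butyldimethylsilyl)oxy]-4-methoxyhexa-1,3-dien-1-yl}-4-[(tert-butyldimethylsilyl)oxy]-7-methoxy-2-(4-methoxyphenyl)-2H-chromene; 16 4-methoxybenzaldehyde
Product: 18 (2R,3R)-5-(benzyloxy)-3-[(2R,3R)-6-(2-hydroxyethyl)-2-(4-methoxyphenyl)-4-oxo-3,4-dihydro-2H-pyran-3-yl]-7-methoxy-2-(4-methoxyphenyl)-2,3-dihydro-4H-chromen-4-one, via cycloadduct 17 (not isolated)
Conditions: [CrCl(L)] (5 mol%; L = (1R,2S)-1-{[3-(1-adamantyl)-2-oxido-5-methylphenyl]methylideneamino}indan-2-olate), 4 Å MS, t-BuOMe, rt; then HF·pyridine, pyridine, THF, −20 °C → rt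
Reagents that add atoms: none
Why: Catalyst-controlled endo hetero-Diels–Alder reaction of the aldehyde with the 1-alkoxy-3-silyloxy diene, in which the trivalent chromium Schiff-base complex selects the aldehyde face and the endo transition state places H2 and H3 cis (2R,3R), after which buffered HF collapses the cycloadduct to the enone with loss of methanol, frees the primary alcohol and protonates the flavene enol silane at C3'' from the face opposite the pseudoaxial C2'' aryl group, giving the cis flavanone (3''R).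

Step 11
Reactants: 18 (2R,3R)-5-(benzyloxy)-3-[(2R,3R)-6-(2-hydroxyethyl)-2-(4-methoxyphenyl)-4-oxo-3,4-dihydro-2H-pyran-3-yl]-7-methoxy-2-(4-methoxyphenyl)-2,3-dihydro-4H-chromen-4-one
Product: 19 {(2R,3R)-3-[(2R,3R)-5-(benzyloxy)-7-methoxy-2-(4-methoxyphenyl)-4-oxo-3,4-dihydro-2H-chromen-3-yl]-2-(4-methoxyphenyl)-4-oxo-3,4-dihydro-2H-pyran-6-yl}acetaldehyde
Conditions: Dess–Martin periodinane, pyridine, CH2Cl2, 0 °C
Reagents that add atoms: none
Why: Dess–Martin oxidation of a primary alcohol under buffered, non-enolising conditions that leave C3 and C3'' untouched; the aldehyde is used crude.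

Step 12
Reactants: 19 {(2R,3R)-3-[(2R,3R)-5-(benzyloxy)-7-methoxy-2-(4-methoxyphenyl)-4-oxo-3,4-dihydro-2H-chromen-3-yl]-2-(4-methoxyphenyl)-4-oxo-3,4-dihydro-2H-pyran-6-yl}acetaldehyde
Product: 20 methyl 4-{(2R,3R)-3-[(2R,3R)-5-(benzyloxy)-7-methoxy-2-(4-methoxyphenyl)-4-oxo-3,4-dihydro-2H-chromen-3-yl]-2-(4-methoxyphenyl)-4-oxo-3,4-dihydro-2H-pyran-6-yl}-3-oxobutanoate
Conditions: N2CHCO2Me, SnCl2 (10 mol%), CH2Cl2, rt
Reagents that add atoms: methyl diazoacetate, COC(=O)C=[N+]=[N-]
Why: Roskamp homologation, in which Lewis-acid-promoted addition of the diazo ester to the aldehyde and a 1,2-hydride shift with loss of N2 give the β-keto ester without any base, ketones being inert under these conditions.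

Step 13
Reactants: 20 methyl 4-{(2R,3R)-3-[(2R,3R)-5-(benzyloxy)-7-methoxy-2-(4-methoxyphenyl)-4-oxo-3,4-dihydro-2H-chromen-3-yl]-2-(4-methoxyphenyl)-4-oxo-3,4-dihydro-2H-pyran-6-yl}-3-oxobutanoate
Product: 21 (2R,3R,2''R,3''R)-5''-(benzyloxy)-5,7-dihydroxy-7''-methoxy-2,2''-bis(4-methoxyphenyl)-[3,3''-bichromane]-4,4''-dione
Conditions: Mg(OMe)2 (3 equiv), MeOH–THF (1:1), 0 °C → rt; then 1 M HCl, 0 °C
Reagents that add atoms: none
Why: Proposed new method: Mg(OMe)2 first gives the chelated C6 enolate of the β-keto ester, but closure should proceed through the minor tautomeric anion formed at C8, a position flanked by the C7 ketone and by C8a of the enone, whose charge is delocalised to O4 so that C4a becomes nucleophilic; C4a adds to the ester carbon C5, methoxide leaves, and the cyclohexenetrione enolises irreversibly to the aromatic ring with hydroxyls at C5 and C7. The closest known reaction type is the biomimetic Claisen cyclisation of 3,5,7-triketo esters to acylphloroglucinols, here applied to a chain whose 5-oxo group is masked as the enol ether of a dihydropyranone. Ring A (C4a, C5, C6, C7, C8, C8a) closes in the 6-(enolexo)-exo-trig mode, since the enolate bond C4=C4a lies outside the new ring and the ester C=O is exocyclic to it. No stereocentre is formed. The step needs C-acylation at C4a to win over aldol closure of C6 onto C4, and this is secured by the pyranone ring, which holds C8 and C4 trans across C4a=C8a so that the aldol ring would contain a trans double bond. It also needs C2, C3, C2'' and C3'' to survive, which rests on the chain methylenes being far more acidic than H3 and H3'', on the weak, chelating base at or below room temperature, and on the 5-hydroxyl that forms and at once hydrogen-bonds the C4 carbonyl.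

Step 14
Reactants: 21 (2R,3R,2''R,3''R)-5''-(benzyloxy)-5,7-dihydroxy-7''-methoxy-2,2''-bis(4-methoxyphenyl)-[3,3''-bichromane]-4,4''-dione
Product: 22 (2R,3R,2''R,3''R)-5,5'',7-trihydroxy-7''-methoxy-2,2''-bis(4-methoxyphenyl)-[3,3''-bichromane]-4,4''-dione (CNP0184936.2)
Conditions: H2 (1 atm), Pd/C (10%), EtOAc, rt
Reagents that add atoms: none
Why: Hydrogenolysis of the single benzyl aryl ether under neutral conditions, so that the cis centres meet neither acid nor base.

Compound list
1 | 1-(2,6-dihydroxy-4-methoxyphenyl)ethan-1-one | CC(=O)c1c(O)cc(OC)cc1O | starting material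
2 | 1-[2-(benzyloxy)-6-hydroxy-4-methoxyphenyl]ethan-1-one | CC(=O)c1c(O)cc(OC)cc1OCc1ccccc1 | intermediate
3 | (E)-1-[2-(benzyloxy)-6-hydroxy-4-methoxyphenyl]-3-(dimethylamino)prop-2-en-1-one | CN(C)/C=C/C(=O)c1c(O)cc(OC)cc1OCc1ccccc1 | intermediate (not isolated)
4 | 5-(benzyloxy)-7-methoxy-4H-chromen-4-one | COc1cc(OCc2ccccc2)c2c(c1)occc2=O | intermediate
5 | (4-methoxyphenyl)boronic acid | COc1ccc(B(O)O)cc1 | starting material
6 | (2R)-5-(benzyloxy)-7-methoxy-2-(4-methoxyphenyl)-2,3-dihydro-4H-chromen-4-one | COc1ccc(cc1)[C@H]1CC(=O)c2c(OCc3ccccc3)cc(OC)cc2O1 | intermediate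
7 | {[(2R)-5-(benzyloxy)-7-methoxy-2-(4-methoxyphenyl)-2H-chromen-4-yl]oxy}(tert-butyl)dimethylsilane | COc1ccc(cc1)[C@H]1C=C(O[Si](C)(C)C(C)(C)C)c2c(OCc3ccccc3)cc(OC)cc2O1 | intermediate (not isolated)
8 | (2S,3S)-5-(benzyloxy)-3-bromo-7-methoxy-2-(4-methoxyphenyl)-2,3-dihydro-4H-chromen-4-one (trans; the C2 descriptor changes only because bromine raises the priority of C3) | COc1ccc(cc1)[C@H]1[C@H](Br)C(=O)c2c(OCc3ccccc3)cc(OC)cc2O1 | intermediate
9 | tert-butyl(but-3-yn-1-yloxy)dimethylsilane | C#CCCO[Si](C)(C)C(C)(C)C | starting material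
10 | N-methoxy-N-methylacetamide | CC(=O)N(C)OC | starting material
11 | 6-[(tert-butyldimethylsilyl)oxy]hex-3-yn-2-one | CC(=O)C#CCCO[Si](C)(C)C(C)(C)C | intermediate
12 | (3E)-6-[(tert-butyldimethylsilyl)oxy]-4-methoxyhex-3-en-2-one | CC(=O)/C=C(/OC)CCO[Si](C)(C)C(C)(C)C | intermediate
13 | (3E)-2,6-bis[(tert-butyldimethylsilyl)oxy]-4-methoxyhexa-1,3-diene | C=C(O[Si](C)(C)C(C)(C)C)/C=C(/OC)CCO[Si](C)(C)C(C)(C)C | intermediate
14 | (2R,3S)-5-(benzyloxy)-3-{(3E)-6-[(tert-butyldimethylsilyl)oxy]-4-methoxy-2-oxohex-3-en-1-yl}-7-methoxy-2-(4-methoxyphenyl)-2,3-dihydro-4H-chromen-4-one (trans) | COc1ccc(cc1)[C@H]1[C@H](CC(=O)/C=C(/OC)CCO[Si](C)(C)C(C)(C)C)C(=O)c2c(OCc3ccccc3)cc(OC)cc2O1 | intermediate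
15 | (2S)-5-(benzyloxy)-3-{(1Z,3E)-2,6-bis[(tert-butyldimethylsilyl)oxy]-4-methoxyhexa-1,3-dien-1-yl}-4-[(tert-butyldimethylsilyl)oxy]-7-methoxy-2-(4-methoxyphenyl)-2H-chromene (aryl-bearing centre unchanged in space) | COc1ccc(cc1)[C@H]1C(/C=C(\O[Si](C)(C)C(C)(C)C)/C=C(/OC)CCO[Si](C)(C)C(C)(C)C)=C(O[Si](C)(C)C(C)(C)C)c2c(OCc3ccccc3)cc(OC)cc2O1 | intermediate
16 | 4-methoxybenzaldehyde | COc1ccc(C=O)cc1 | starting material
17 | (5R,6R)-2-methoxy-2-{2-[(tert-butyldimethylsilyl)oxy]ethyl}-4-[(tert-butyldimethylsilyl)oxy]-6-(4-methoxyphenyl)-5-{(2S)-5-(benzyloxy)-4-[(tert-butyldimethylsilyl)oxy]-7-methoxy-2-(4-methoxyphenyl)-2H-chromen-3-yl}-5,6-dihydro-2H-pyran (ketal carbon as a mixture) | COc1ccc([C@@H]2OC(OC)(CCO[Si](C)(C)C(C)(C)C)C=C(O[Si](C)(C)C(C)(C)C)[C@@H]2C2=C(O[Si](C)(C)C(C)(C)C)c3c(OCc4ccccc4)cc(OC)cc3O[C@H]2c2ccc(OC)cc2)cc1 | intermediate (not isolated)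
18 | (2R,3R)-5-(benzyloxy)-3-[(2R,3R)-6-(2-hydroxyethyl)-2-(4-methoxyphenyl)-4-oxo-3,4-dihydro-2H-pyran-3-yl]-7-methoxy-2-(4-methoxyphenyl)-2,3-dihydro-4H-chromen-4-one | COc1ccc([C@@H]2OC(CCO)=CC(=O)[C@@H]2[C@H]2C(=O)c3c(OCc4ccccc4)cc(OC)cc3O[C@H]2c2ccc(OC)cc2)cc1 | intermediate
19 | {(2R,3R)-3-[(2R,3R)-5-(benzyloxy)-7-methoxy-2-(4-methoxyphenyl)-4-oxo-3,4-dihydro-2H-chromen-3-yl]-2-(4-methoxyphenyl)-4-oxo-3,4-dihydro-2H-pyran-6-yl}acetaldehyde | COc1ccc([C@@H]2OC(CC=O)=CC(=O)[C@@H]2[C@H]2C(=O)c3c(OCc4ccccc4)cc(OC)cc3O[C@H]2c2ccc(OC)cc2)cc1 | intermediate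
20 | methyl 4-{(2R,3R)-3-[(2R,3R)-5-(benzyloxy)-7-methoxy-2-(4-methoxyphenyl)-4-oxo-3,4-dihydro-2H-chromen-3-yl]-2-(4-methoxyphenyl)-4-oxo-3,4-dihydro-2H-pyran-6-yl}-3-oxobutanoate | COc1ccc([C@@H]2OC(CC(=O)CC(=O)OC)=CC(=O)[C@@H]2[C@H]2C(=O)c3c(OCc4ccccc4)cc(OC)cc3O[C@H]2c2ccc(OC)cc2)cc1 | intermediate
21 | (2R,3R,2''R,3''R)-5''-(benzyloxy)-5,7-dihydroxy-7''-methoxy-2,2''-bis(4-methoxyphenyl)-[3,3''-bichromane]-4,4''-dione | COc1ccc([C@@H]2Oc3cc(O)cc(O)c3C(=O)[C@@H]2[C@H]2C(=O)c3c(OCc4ccccc4)cc(OC)cc3O[C@H]2c2ccc(OC)cc2)cc1 | intermediate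
22 | (2R,3R,2''R,3''R)-5,5'',7-trihydroxy-7''-methoxy-2,2''-bis(4-methoxyphenyl)-[3,3''-bichromane]-4,4''-dione | COc1ccc([C@@H]2Oc3cc(O)cc(O)c3C(=O)[C@@H]2[C@H]2C(=O)c3c(O)cc(OC)cc3O[C@H]2c2ccc(OC)cc2)cc1 | target

Total step count: 14. Longest linear sequence: 11 steps (steps 1–4 and 8–14); the diene 13 is made in 3 steps (5–7) and joins at step 8.

Steps most likely to fail

1. Step 13 (proposed new method). The chain may stay parked as the unreactive C6 enolate, or enolisation at C3'' with reversible opening of the flavanone ring may erode the cis centres before ring A closes. The fallback uses known reactions only: ring A of unit 1 is brought in ready-made and two flavanones are joined at C3–C3''. It sets out from 8. Commercial 1-[2,4-bis(benzyloxy)-6-hydroxyphenyl]ethan-1-one is taken through the operations of steps 2 and 3, by way of the enaminone F1 and 5,7-bis(benzyloxy)-4H-chromen-4-one F2 and then asymmetric arylation with 5, to (2R)-5,7-bis(benzyloxy)-2-(4-methoxyphenyl)chroman-4-one F3. Its silyl enol ether F4 (TBSOTf, Et3N) is coupled with 8 under the photoredox conditions of step 8 and should give the trans,trans tri-O-benzyl biflavanone F5. Double soft enolisation (TBSOTf, Et3N) gives the bis(silyl enol ether) F6, and kinetic protonation with HF·pyridine at −40 °C, each proton entering anti to the neighbouring aryl group, should give the cis,cis tri-O-benzyl biflavanone F7. Hydrogenolysis of its three benzyl ethers (H2, Pd/C, EtOAc) comes back to the route at 22.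

2. Step 10. With the 1,1-disubstituted diene terminus the cycloaddition may turn into a stepwise Mukaiyama aldol–cyclisation, which would weaken both the endo (cis) preference and the facial control of the catalyst, and the electron-rich aldehyde may react slowly. The fallback sets out from 15 and replaces the cycloaddition by a Mukaiyama aldol reaction with 16 that is syn-selective whatever the enol silane geometry, catalysed by the chiral acyloxyborane made from BH3·THF and (2R,3R)-2-O-(2,6-diisopropoxybenzoyl)tartaric acid (EtCN, −78 °C). This gives the syn-aldol silyl ether F8. HF·pyridine and then TFA (CH2Cl2, 0 °C) remove the silyl groups, protonate C3'' as in step 10 and close the pyranone by oxa-Michael addition and loss of methanol, coming back to the route at 18.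

3. Step 8. The C3'' radical is hindered: over-reduction to the enolate followed by loss of bromide to the flavone, or radical addition too slow to compete with hydrogen abstraction, would starve the coupling. The fallback generates the radical by oxidation instead of reduction. It sets out from 7, which is isolated by stopping step 4 before the NBS addition, and cross-couples it with 13 by (NH4)2Ce(NO3)6 and NaHCO3 in MeCN at −30 °C (oxidative heterocoupling of two silyl enol ethers). It comes back to the route at 14 and makes no new compound.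

Further compounds
F1 | step 13 | (E)-1-[2,4-bis(benzyloxy)-6-hydroxyphenyl]-3-(dimethylamino)prop-2-en-1-one | CN(C)/C=C/C(=O)c1c(O)cc(OCc2ccccc2)cc1OCc1ccccc1
F2 | step 13 | 5,7-bis(benzyloxy)-4H-chromen-4-one | O=c1ccoc2cc(OCc3ccccc3)cc(OCc3ccccc3)c12
F3 | step 13 | (2R)-5,7-bis(benzyloxy)-2-(4-methoxyphenyl)-2,3-dihydro-4H-chromen-4-one | COc1ccc(cc1)[C@H]1CC(=O)c2c(OCc3ccccc3)cc(OCc3ccccc3)cc2O1
F4 | step 13 | {[(2R)-5,7-bis(benzyloxy)-2-(4-methoxyphenyl)-2H-chromen-4-yl]oxy}(tert-butyl)dimethylsilane | COc1ccc(cc1)[C@H]1C=C(O[Si](C)(C)C(C)(C)C)c2c(OCc3ccccc3)cc(OCc3ccccc3)cc2O1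
F5 | step 13 | (2R,3S,2''R,3''S)-5,5'',7-tris(benzyloxy)-7''-methoxy-2,2''-bis(4-methoxyphenyl)-[3,3''-bichromane]-4,4''-dione (trans,trans) | COc1ccc([C@@H]2Oc3cc(OCc4ccccc4)cc(OCc4ccccc4)c3C(=O)[C@H]2[C@@H]2C(=O)c3c(OCc4ccccc4)cc(OC)cc3O[C@H]2c2ccc(OC)cc2)cc1
F6 | step 13 | 4,4''-bis(tert-butyldimethylsilyl) bis(enol ether) of F5 (3,3''-linked bis-2H-chromene, aryl-bearing centres unchanged in space) | COc1ccc([C@@H]2Oc3cc(OCc4ccccc4)cc(OCc4ccccc4)c3C(O[Si](C)(C)C(C)(C)C)=C2C2=C(O[Si](C)(C)C(C)(C)C)c3c(OCc4ccccc4)cc(OC)cc3O[C@H]2c2ccc(OC)cc2)cc1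
F7 | step 13 | (2R,3R,2''R,3''R)-5,5'',7-tris(benzyloxy)-7''-methoxy-2,2''-bis(4-methoxyphenyl)-[3,3''-bichromane]-4,4''-dione (cis,cis) | COc1ccc([C@@H]2Oc3cc(OCc4ccccc4)cc(OCc4ccccc4)c3C(=O)[C@@H]2[C@H]2C(=O)c3c(OCc4ccccc4)cc(OC)cc3O[C@H]2c2ccc(OC)cc2)cc1
F8 | step 10 | syn-aldol silyl ether: (1R,2R,4E)-2-{(2S)-5-(benzyloxy)-4-[(tert-butyldimethylsilyl)oxy]-7-methoxy-2-(4-methoxyphenyl)-2H-chromen-3-yl}-1,7-bis[(tert-butyldimethylsilyl)oxy]-5-methoxy-1-(4-methoxyphenyl)hept-4-en-3-one | COc1ccc([C@H](O[Si](C)(C)C(C)(C)C)[C@H](C(=O)/C=C(/OC)CCO[Si](C)(C)C(C)(C)C)C2=C(O[Si](C)(C)C(C)(C)C)c3c(OCc4ccccc4)cc(OC)cc3O[C@H]2c2ccc(OC)cc2)cc1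
F0 | step 8 | none | none
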